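At early times G has two ways out of any of these flasks, capture by Z and doubling with itself, and the set-ups below share it differently between the two.

all flasks: Z 0.2 mol%

| run | G | Q | time | remark |
|---|---|---|---|---|
| Tuesday's | 20 mM | 0.950 equiv (fed, over 4.00 h) | 5.0 h | all but Q at the start; Q goes in evenly over 4.00 h, the run ends at 5.0 h |
| Friday's | 20 mM | 0.950 equiv |  | a single well-mixed tank run continuously and read at steady state, 5.0 h in it on average |
| Wednesday's | 20 mM | 0.950 equiv | 5.0 h | a closed flask charged with all of it at once and left for 5.0 h |
| Sunday's | 20 mM (fed, over 4.00 h) | 0.950 equiv | 5.0 h | all but G at the start; G goes in evenly over 4.00 h, the run ends at 5.0 h |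

    Q.L → Z + D (k1 = 1110 /min)
    Q + L ⇌ Q.L (K2 = 98 /M, k2 = 98600 /M/min)
    G.Z ⇌ L (K3 = 0.57, k3 = 150 /min)
    G + Z → G.Z (k4 = 1070 /M/min)
    2 G → G2 (k5 = 1.39 /M/min)

- in percentages every species weighs as the G in it: one G2 counts as two
- a doubled species enters its step squared and goes two at a time
- the stated concentrations are those of everything mixed, before any reaction; amounts are the same in each set-up
- the feed brings no volume worth counting
- run time (Tuesday's): 5.0 h

- the set-up with the highest amount of D at the outlet or at the end, in percent of the G put in ("none" if the first two lie within 2 percentage points) (Tuesday's / Friday's / Wednesday's / Sunday's / none)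
- amount of D at the outlet or at the end, in percent of the G put in, Tuesday's
- amount of D at the outlet or at the end, in percent of the G put in, Friday's
- amount of D at the outlet or at the end, in percent of the G put in, Wednesday's
- amount of D at the outlet or at the end, in percent of the G put in, Sunday's

Take Wednesday's flask, charged at once, and look at rates per G. Capture goes at its constant times c_Z, and doubling at its constant times c_G, with two G lost per turn:

capture, per G: 0.0428 /min

doubling, per G, at the start: 0.0556 /min

Call capture over doubling at the start S, the selectivity factor:

S = 0.770

So you begin with doubling ahead.

Two things slow these rates. Capture per G holds as long as c_Z does, and I take Z as the resting state, since G.Z moves on at 150 /min, forward step alone, and capture of the charge runs slower. Reckoned on that forward step, with L and Q.L left out of the balance, waiting in G.Z costs a factor 0.875 at the start; I ignore it, so my figure is generous. Doubling per G falls with c_G itself. Take c_G down by a factor 10 and the ratio reads 7.70.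

Summing the share that goes to capture as c_G falls to nothing gives a logarithm:

D share, Wednesday's = S ln(1 + 1/S) = 64.1%

I reckoned no further than that flask.

The forecast names Sunday's as best, with 32.5% for Tuesday's, 85% for Friday's, 61.5% for Wednesday's and 89.2% for Sunday's. Its Wednesday's figure is lower than mine. Its ground: “Dimerisation is second order in G, so low G favours D.”

The simulation gives 33.9% for Tuesday's, 85.0% for Friday's, 61.5% for Wednesday's and 89.6% for Sunday's, so Sunday's is best.

Sunday's flask held unbound G at 8.91% of the charge at 2.50 h, which, with Z counted at its full charge (it stood at 97.5% then), puts the ratio there at 8.64, well above Wednesday's opening S. Now give Wednesday's flask more Z, 0.5 mol%. S scales with the loading to 1.92, and the same logarithm gives 80.5%. That flask gave 78.4%, with 17% of its Q left.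

The rate constants were drawn at random within sensible limits; no experiment stands behind them.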